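- I wanted to know, for the flask, how many monomer units a chain held on average and what part of J had reacted by 15 s.

J 2.0 × 10⁻⁴ M; D 0.0600 mM; L 13 µM; time 15 s

    Q + D → Q.D (k1 = 210 M⁻¹ s⁻¹)
    J + Q → X + Q, rate k2*[Q]*[J] (k2 = 4900 M⁻¹ s⁻¹)
    J + L → Q + X (k3 = 3700 M⁻¹ s⁻¹)
    Q + J → Q.J (k4 = 180 M⁻¹ s⁻¹)

* average number of monomer units in a chain (chains begun, living or dead) at 15 s
* part of the J that has reacted at 15 s

- The flask looked contradictory: k2 stood at 1.32 times k3, yet L at the charged c(J) had a half-life of 0.937 s, while J, facing a c(Q) equal to the charge of L, had 10.5 s.
- This cleared up once I treated each loss as pseudo-first-order: L met c(J), J met c(Q), and the charged c(J) stood at 15.4 times the charge of L, so L went at 0.740 s⁻¹, faster than J at 0.0660 s⁻¹, and I put the crossing from initiation to growth at about 1.35 s, the lifetime of L at the charged c(J).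
- I therefore took the charge of L as the count of chains begun and as the starting c(Q), took that delay off the time, and thinned c(Q) at mid-run by its loss to D and J, which at an assumed c(J) of 100 µM came to 0.0306 s⁻¹.
- That gave the dose, 0.717, the number of lifetimes of J that the living ends served by the asked time, and I took exp(−dose) as the part of J left.
- So I reckoned c at 51.2 %, and dp, as the charge ratio times c times the growth share k2/(k2+k4), at 7.59.
- The forecast gave dp 7.9 and c 53 %, on the ground that “L is used up quickly”.
- The simulated flask gave dp 7.95 and c 53.3 %, and that c, put through the same exponential with the J taken up by L counted in it, corresponds to a dose of 0.761 against my 0.717.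
- My dose scaled with the charge of L when I held the time, the delay and the reckoned loss, so for the neighbouring flask with 2.2 × 10⁻⁵ M of L I reckoned a dose of 1.21, hence c 70.3 % and dp 6.16; that neighbouring flask gave c 73.4 % and dp 6.49.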